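**Assumption:** the target has no stereocentre and no stereogenic double bond, so it is one achiral compound and no asymmetric step is needed. Ring intermediates 3–5 and 11–13 are racemic, and their stereocentres vanish on aromatisation.

## Retrosynthetic overview

1. Target 22 ⇐ double hydrogenolysis of the dibenzyl-protected depside 21 ⇐ aryl ester (depside) bond between acid 9 and phenol 19.
2. Acid 9 ⇐ methyl 2,4-dihydroxy-6-pentylbenzoate 6; phenol 19 ⇐ methyl 2,4-dihydroxy-6-propylbenzoate 14 (protecting-group and O-alkylation steps only).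
3. 6 and 14 ⇐ aromatisation of cyclohexane-1,3-dione esters 4 and 12 ⇐ intermolecular Michael addition of dimethyl malonate 1 to enones 2 and 10, then Dieckmann closure.
4. Ring order: the pentyl ring (A) is built first (steps 1–2), then the propyl ring (B) (steps 6–7); they are joined in step 13 and no further ring is formed.

## Route

Step 1
Reactants: 1 dimethyl malonate; 2 (E)-non-3-en-2-one
Product: 4 methyl 2,4-dioxo-6-pentylcyclohexane-1-carboxylate, via Michael adduct 3 (not isolated)
Conditions: NaOMe (1.2 equiv), MeOH, reflux, 4 h; then aq. HCl, 0 °C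
Reagents that add atoms: none
Why: The malonate enolate adds 1,4 to the enone (intermolecular Michael addition, the key C–C bond) and the methyl-ketone enolate of 3 then closes the ring on one ester (Dieckmann/Claisen condensation), driven by the stabilised β-diketone enolate; the racemic stereocentres are erased in step 2.

Step 2
Reactants: 4 methyl 2,4-dioxo-6-pentylcyclohexane-1-carboxylate
Product: 6 methyl 2,4-dihydroxy-6-pentylbenzoate, via bromo-dione ester 5 (not isolated)
Conditions: Br2 (1.0 equiv), DMF, 0 °C → 80 °C, 12 h; aq. NaHSO3 work-up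
Reagents that add atoms: none
Why: Bromination of the enolised 1,3-dione gives 5, which on warming in DMF loses HBr and tautomerises to the resorcinol ester (bromination–dehydrobromination aromatisation); one equivalent of Br2 limits ring bromination.

Step 3
Reactants: 6 methyl 2,4-dihydroxy-6-pentylbenzoate
Product: 7 methyl 2-hydroxy-4-methoxy-6-pentylbenzoate
Conditions: MeI (1.1 equiv), K2CO3 (1.2 equiv), acetone, reflux, 6 h
Reagents that add atoms: iodomethane, CI
Why: Williamson ether synthesis is selective for the 4-OH because the 2-OH is hydrogen-bonded to the ester carbonyl and much less nucleophilic.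

Step 4
Reactants: 7 methyl 2-hydroxy-4-methoxy-6-pentylbenzoate
Product: 8 methyl 2-(benzyloxy)-4-methoxy-6-pentylbenzoate
Conditions: BnBr (1.3 equiv), K2CO3 (2 equiv), DMF, 60 °C, 8 h
Reagents that add atoms: benzyl bromide, BrCc1ccccc1
Why: Under forcing Williamson conditions in DMF the chelated 2-OH is benzylated, masking it for the later esterification.

Step 5
Reactants: 8 methyl 2-(benzyloxy)-4-methoxy-6-pentylbenzoate
Product: 9 2-(benzyloxy)-4-methoxy-6-pentylbenzoic acid
Conditions: KOH (10 equiv), DMSO/H2O 4:1, 90 °C, 8 h; then cold 2 M HCl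
Reagents that add atoms: potassium hydroxide, [K+].[OH-]
Why: Poorly solvated hydroxide in aqueous DMSO saponifies the di-ortho-substituted methyl ester, and the benzyl and methyl ethers are inert to base.

Step 6
Reactants: 1 dimethyl malonate; 10 (E)-hept-3-en-2-one
Product: 12 methyl 2,4-dioxo-6-propylcyclohexane-1-carboxylate, via Michael adduct 11 (not isolated)
Conditions: NaOMe (1.2 equiv), MeOH, reflux, 4 h; then aq. HCl, 0 °C
Reagents that add atoms: none
Why: Same intermolecular Michael addition followed by Dieckmann condensation as step 1; the racemic stereocentres are erased in step 7.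

Step 7
Reactants: 12 methyl 2,4-dioxo-6-propylcyclohexane-1-carboxylate
Product: 14 methyl 2,4-dihydroxy-6-propylbenzoate, via bromo-dione ester 13 (not isolated)
Conditions: Br2 (1.0 equiv), DMF, 0 °C → 80 °C, 12 h; aq. NaHSO3 work-up
Reagents that add atoms: none
Why: Bromination–dehydrobromination aromatisation of the 1,3-dione, as in step 2.

Step 8
Reactants: 14 methyl 2,4-dihydroxy-6-propylbenzoate
Product: 15 methyl 4-(benzyloxy)-2-hydroxy-6-propylbenzoate
Conditions: BnBr (1.05 equiv), K2CO3 (1.1 equiv), acetone, reflux, 8 h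
Reagents that add atoms: benzyl bromide, BrCc1ccccc1
Why: Williamson benzylation goes to the free 4-OH and leaves the chelated 2-OH untouched.

Step 9
Reactants: 15 methyl 4-(benzyloxy)-2-hydroxy-6-propylbenzoate
Product: 16 methyl 4-(benzyloxy)-2-methoxy-6-propylbenzoate
Conditions: MeI (3 equiv), K2CO3 (2 equiv), DMF, 40 °C, 12 h
Reagents that add atoms: iodomethane, CI
Why: Excess MeI in DMF methylates the remaining hydrogen-bonded phenol (Williamson ether synthesis).

Step 10
Reactants: 16 methyl 4-(benzyloxy)-2-methoxy-6-propylbenzoate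
Product: 17 4-(benzyloxy)-2-methoxy-6-propylbenzoic acid
Conditions: KOH (10 equiv), DMSO/H2O 4:1, 90 °C, 8 h; then cold 2 M HCl
Reagents that add atoms: potassium hydroxide, [K+].[OH-]
Why: Saponification of the hindered methyl ester in aqueous DMSO, as in step 5; the ethers survive.

Step 11
Reactants: 17 4-(benzyloxy)-2-methoxy-6-propylbenzoic acid
Product: 18 4-hydroxy-2-methoxy-6-propylbenzoic acid
Conditions: H2 (1 atm), 10% Pd/C, EtOAc, rt, 3 h
Reagents that add atoms: none
Why: Catalytic hydrogenolysis cleaves the benzyl aryl ether and leaves the acid, methyl ether and arene untouched.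

Step 12
Reactants: 18 4-hydroxy-2-methoxy-6-propylbenzoic acid
Product: 19 benzyl 4-hydroxy-2-methoxy-6-propylbenzoate
Conditions: BnBr (1.05 equiv), KHCO3 (1.2 equiv), DMF, rt → 40 °C, 6 h
Reagents that add atoms: benzyl bromide, BrCc1ccccc1
Why: Bicarbonate ionises only the carboxylic acid, so SN2 O-alkylation gives the benzyl ester chemoselectively and the phenol stays free.

Step 13
Reactants: 9 2-(benzyloxy)-4-methoxy-6-pentylbenzoic acid; 19 benzyl 4-hydroxy-2-methoxy-6-propylbenzoate
Product: 21 benzyl 4-{[2-(benzyloxy)-4-methoxy-6-pentylbenzoyl]oxy}-2-methoxy-6-propylbenzoate, via mixed trifluoroacetic anhydride 20 (not isolated)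
Conditions: TFAA (4 equiv), dry toluene, rt, 3 h
Reagents that add atoms: none
Why: TFAA turns the hindered electron-rich acid into a mixed anhydride (acylium-like), which acylates the only free phenol of 19 (mixed-anhydride esterification, the standard depside coupling).

Step 14
Reactants: 21 benzyl 4-{[2-(benzyloxy)-4-methoxy-6-pentylbenzoyl]oxy}-2-methoxy-6-propylbenzoate
Product: 22 4-[(2-hydroxy-4-methoxy-6-pentylbenzoyl)oxy]-2-methoxy-6-propylbenzoic acid (target)
Conditions: H2 (1 atm), 10% Pd/C, EtOAc, rt, 2 h
Reagents that add atoms: none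
Why: Hydrogenolysis removes the benzyl ether and the benzyl ester in one operation (two equivalents of toluene), while the aryl ester linkage and the methyl ethers are stable to H2/Pd.

## Compound list

1 | dimethyl malonate | COC(=O)CC(=O)OC | starting material
2 | (E)-non-3-en-2-one | CCCCC/C=C/C(C)=O | starting material
3 | dimethyl 2-(2-oxononan-4-yl)propanedioate (racemic Michael adduct, formed as its sodium enolate) | CCCCCC(CC(C)=O)C(C(=O)OC)C(=O)OC | intermediate
4 | methyl 2,4-dioxo-6-pentylcyclohexane-1-carboxylate (racemic; mainly the enol, methyl 2-hydroxy-4-oxo-6-pentylcyclohex-2-ene-1-carboxylate) | CCCCCC1CC(=O)CC(=O)C1C(=O)OC | intermediate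
5 | methyl 3-bromo-2,4-dioxo-6-pentylcyclohexane-1-carboxylate (racemic) | CCCCCC1CC(=O)C(Br)C(=O)C1C(=O)OC | intermediate
6 | methyl 2,4-dihydroxy-6-pentylbenzoate (methyl olivetolate) | CCCCCc1cc(O)cc(O)c1C(=O)OC | intermediate
7 | methyl 2-hydroxy-4-methoxy-6-pentylbenzoate | CCCCCc1cc(OC)cc(O)c1C(=O)OC | intermediate
8 | methyl 2-(benzyloxy)-4-methoxy-6-pentylbenzoate | CCCCCc1cc(OC)cc(OCc2ccccc2)c1C(=O)OC | intermediate
9 | 2-(benzyloxy)-4-methoxy-6-pentylbenzoic acid | CCCCCc1cc(OC)cc(OCc2ccccc2)c1C(=O)O | intermediate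
10 | (E)-hept-3-en-2-one | CCC/C=C/C(C)=O | starting material
11 | dimethyl 2-(2-oxoheptan-4-yl)propanedioate (racemic Michael adduct, formed as its sodium enolate) | CCCC(CC(C)=O)C(C(=O)OC)C(=O)OC | intermediate
12 | methyl 2,4-dioxo-6-propylcyclohexane-1-carboxylate (racemic; mainly the enol) | CCCC1CC(=O)CC(=O)C1C(=O)OC | intermediate
13 | methyl 3-bromo-2,4-dioxo-6-propylcyclohexane-1-carboxylate (racemic) | CCCC1CC(=O)C(Br)C(=O)C1C(=O)OC | intermediate
14 | methyl 2,4-dihydroxy-6-propylbenzoate (methyl divarinate) | CCCc1cc(O)cc(O)c1C(=O)OC | intermediate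
15 | methyl 4-(benzyloxy)-2-hydroxy-6-propylbenzoate | CCCc1cc(OCc2ccccc2)cc(O)c1C(=O)OC | intermediate
16 | methyl 4-(benzyloxy)-2-methoxy-6-propylbenzoate | CCCc1cc(OCc2ccccc2)cc(OC)c1C(=O)OC | intermediate
17 | 4-(benzyloxy)-2-methoxy-6-propylbenzoic acid | CCCc1cc(OCc2ccccc2)cc(OC)c1C(=O)O | intermediate
18 | 4-hydroxy-2-methoxy-6-propylbenzoic acid | CCCc1cc(O)cc(OC)c1C(=O)O | intermediate
19 | benzyl 4-hydroxy-2-methoxy-6-propylbenzoate | CCCc1cc(O)cc(OC)c1C(=O)OCc1ccccc1 | intermediate
20 | 2-(benzyloxy)-4-methoxy-6-pentylbenzoic trifluoroacetic anhydride | CCCCCc1cc(OC)cc(OCc2ccccc2)c1C(=O)OC(=O)C(F)(F)F | intermediate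
21 | benzyl 4-{[2-(benzyloxy)-4-methoxy-6-pentylbenzoyl]oxy}-2-methoxy-6-propylbenzoate | CCCCCc1cc(OC)cc(OCc2ccccc2)c1C(=O)Oc1cc(CCC)c(C(=O)OCc2ccccc2)c(OC)c1 | intermediate
22 | 4-[(2-hydroxy-4-methoxy-6-pentylbenzoyl)oxy]-2-methoxy-6-propylbenzoic acid | CCCCCc1cc(OC)cc(O)c1C(=O)Oc1cc(CCC)c(C(=O)O)c(OC)c1 | target

## Step count and risks

Total steps: 14. Longest linear sequence: 9 steps (6 → 7 → 8 → 9 → 10 → 11 → 12 → 13 → 14).

**Step 2 (aromatisation of the dione ester).** Risks are over-bromination of the resorcinol and incomplete loss of HBr. The fallback sets out from 4 and comes back at 6. Dione 4 is treated with excess Br2 (3 equiv) in acetic acid at room temperature, which brominates exhaustively and aromatises in one go to methyl 3,5-dibromo-2,4-dihydroxy-6-pentylbenzoate F1. Reductive debromination of this dibromide (H2, Pd/C, NaOAc, MeOH, rt) then gives 6, so over-bromination is used deliberately and corrected afterwards.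

**Step 12 (carboxyl-selective benzylation).** The risk is competing O-benzylation of the fairly acidic para-phenol. The fallback sets out from 18 and comes back at 19. The phenol of 18 is first acetylated (Ac2O, pyridine, rt, aqueous work-up) to 4-acetoxy-2-methoxy-6-propylbenzoic acid F2. The acid is then benzylated without any selectivity issue (BnBr, KHCO3, DMF, rt) to benzyl 4-acetoxy-2-methoxy-6-propylbenzoate F3. The aryl acetate is finally removed by mild methanolysis (catalytic K2CO3, MeOH, 0 °C), which the hindered benzyl ester survives, giving 19.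

**Step 13 (depside coupling of the di-ortho-substituted acid).** Risks are low conversion, C-acylation and acid-mediated loss of the benzyl ether. The fallback sets out from 9 and comes back at 21. Acid 9 is converted with oxalyl chloride and catalytic DMF in CH2Cl2 (0 °C → rt) into 2-(benzyloxy)-4-methoxy-6-pentylbenzoyl chloride F4. This is added to the sodium phenoxide of 19 (NaH, THF, 0 °C → rt) to give 21 under basic, non-acidic conditions.

## Further compounds

F1 | step 2 | methyl 3,5-dibromo-2,4-dihydroxy-6-pentylbenzoate | CCCCCc1c(Br)c(O)c(Br)c(O)c1C(=O)OC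
F2 | step 12 | 4-acetoxy-2-methoxy-6-propylbenzoic acid | CCCc1cc(OC(C)=O)cc(OC)c1C(=O)O
F3 | step 12 | benzyl 4-acetoxy-2-methoxy-6-propylbenzoate | CCCc1cc(OC(C)=O)cc(OC)c1C(=O)OCc1ccccc1
F4 | step 13 | 2-(benzyloxy)-4-methoxy-6-pentylbenzoyl chloride | CCCCCc1cc(OC)cc(OCc2ccccc2)c1C(=O)Cl
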